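At early times target forms at nearly the same percent per minute in the green and red runs, although red takes gas into target at 0.395 mM min⁻¹ and green at 0.0140 mM min⁻¹, far faster.

| flask | substrate | gas phase | remark | time |
|---|---|---|---|---|
| green | 0.81 mM | 1 mM (held) | run made earlier |  |
| red | 21 mM | 1 mM (held) | run made earlier |  |
| eta | 0.60 mM | 1.0 mM (held) |  | 40 min |
| gamma | 2.0 mM | 1.0 mM (held) |  | 40 min |
| delta | 5.0 mM | 1.0 mM (held) |  | 40 min |
| theta | 15 mM | 1.0 mM (held) |  | 40 min |

| run | time / min | target / % | substrate / % |
|---|---|---|---|
| green | 4.00 | 6.9 | 89.0 |
| green | 8.00 | 13.3 | 78.8 |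
| green | 12.0 | 18.3 | 71.7 |
| green | 15.0 | 21.2 | 65.3 |
| green | 20.0 | 25.0 | 57.7 |
| green | 25.0 | 29.1 | 51.3 |
| green | 30.0 | 31.8 | 46.0 |
| red | 2.50 | 4.7 | 93.5 |
| red | 3.00 | 6.1 | 92.2 |
| red | 5.00 | 7.3 | 85.3 |
| red | 8.00 | 12.5 | 79.5 |
| red | 12.0 | 18.0 | 71.6 |
| red | 20.0 | 25.4 | 57.4 |
| red | 30.0 | 31.3 | 47.0 |

(standard deviation of a reading: 0.5 percentage points)

- at the start none of the gas is dissolved
- the analysis behind the earlier runs scatters by 0.5 percentage points, standard deviation
- reactions considered so far: 2 dissolved gas -> homo dimer; substrate -> side product; substrate + dissolved gas <-> target; gas phase <-> dissolved gas; dissolved gas -> decomposed reagent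
- "hardly changes" means that all values lie within two and a half points (for a concentration: within two and a half percent of the largest)

* amount of target at the end, in percent of the substrate charged for eta, gamma, delta, theta, in this order
* the shape of the row from first to last (rises all the way / falls, then rises / hardly changes / rises, then falls / falls all the way)

Take dissolution as the fast step, settled at each moment. Dissolved gas then sags below saturation by an amount that grows with the draw, and the draw into target grows with the charge, so I reckon with the extra sag that extra charge adds; the chemistry is pseudo-first-order in substrate as far as that extra sag stays small. At 30.0 min red stands 0.5 percentage points below green in target, no more than the scatter, over 20.2 mM of extra charge. That reads 2.48 × 10⁻⁴ mM⁻¹: this is the sag coefficient, the target lost, as a fraction of the charge, per extra millimolar charged.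

Theta against eta therefore loses 0.36 points. The bound from below is zero, since a lighter charge draws less. The bound from above counts red's extra unreacted substrate, 1 point at that time, as lost target, which scales to 0.71 points. Both lie inside the margin for a row that hardly changes.

For the level, green's target stands at 31.8%, the bound from below if it gains nothing more. Its slope from 20.0 min to 30.0 min, held straight on, gives 38.6% from above. Green gained 21.2% in its first 15.0 min and half that in the next. Continuing this halving gives 35.7% for eta and 35.3% for theta.

The forecast, inside both brackets, set 36%, 36%, 36%, 36%, hardly changes, holding that “dissolved gas stays effectively constant”.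

The flasks give 35.0%, 35.0%, 34.9%, 34.6%: hardly changes.

    2 dissolved gas → homo dimer (k = 0.500 M⁻¹ s⁻¹)
    substrate → side product (k = 1.80 × 10⁻⁴ s⁻¹)
    substrate + dissolved gas ⇌ target (K = 1300 M⁻¹, k = 0.340 M⁻¹ s⁻¹)
    gas phase ⇌ dissolved gas, rate k4*(csat - [dissolved gas]) (kL = 0.140 s⁻¹)
    dissolved gas → decomposed reagent (k = 6.80 × 10⁻⁵ s⁻¹)

Theta ends 0.4 points below eta. At 20.0 min its dissolved gas stands at 0.979 mM against 0.992 mM in eta, with saturation at 1.0 mM. The sag coefficient puts delta 0.11 points below eta, and delta ends 0.1 points below it.

The runs are calculated with constants of no real substance; noise was put on by code.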